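**Retrosynthetic overview**
- Target 18 ← aldehyde 17 (CHO → CH2OH) ← allyl compound 16 (allyl → prenyl by cross-metathesis) ← fully protected diaryl ether 15 (one global Lewis-acid deprotection).
- Key disconnection in ring A (benzoic acid numbering: C1 CO2H, C2 OH, C3 side chain, C6 O-aryl): the C6–O(ring B) ether bond and the C1–carboxyl bond are cut together. This leads to a C1≡C6 aryne whose C2 oxygen carries the carboxyl carbon as a tert-butyl carbonate (from 8) and to the phenoxide of ring B (from 10).
- Aryne precursor 8 ← 2-bromoresorcinol 1 by retro-Brook silylation/triflation, O-allylation, aromatic Claisen rearrangement (sets the C3 side chain) and Boc protection.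
- Ring B phenol 10 ← aldehyde 9 by acetalization. No ring is constructed: both benzene rings are bought, and ring A receives its C6 and C1 substituents in the key step.

Key step: step 6

Remark on the chemistry: the target has no stereocentre and no stereogenic double bond, so nothing stereochemical has to be set; compounds 1 and 9 are taken as catalogue compounds.

Step 1
Reactants: 1 2-bromobenzene-1,3-diol (2-bromoresorcinol)
Product: 5 3-hydroxy-2-(trimethylsilyl)phenyl trifluoromethanesulfonate, via bis-silyl ether 2 (not isolated), via lithium phenoxide 3 (not isolated), via silyl ether triflate 4 (not isolated)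
Conditions: HMDS, THF, reflux, then evaporation; n-BuLi, THF, −78 °C; Tf2O, −78 °C; then citric acid, MeOH/H2O, 0 °C
Reagents that add atoms: hexamethyldisilazane, C[Si](C)(C)N[Si](C)(C)C; trifluoromethanesulfonic anhydride, O=S(=O)(OS(=O)(=O)C(F)(F)F)C(F)(F)F
Why: O-silylation, bromine–lithium exchange and retro-Brook (1,3 O-to-C) silyl migration should give a single lithium phenoxide that is trapped by Tf2O, which desymmetrizes the diol without statistics (the standard entry to ortho-silylaryl triflates from ortho-bromophenols), and the remaining aryl silyl ether should fall off on mild acidic work-up.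

Step 2
Reactants: 5 3-hydroxy-2-(trimethylsilyl)phenyl trifluoromethanesulfonate
Product: 6 3-(allyloxy)-2-(trimethylsilyl)phenyl trifluoromethanesulfonate
Conditions: allyl alcohol, PPh3, DIAD, THF, 0 °C to rt
Reagents that add atoms: allyl alcohol, C=CCO
Why: Mitsunobu etherification alkylates the phenol under neutral conditions, which avoids the base-induced carbon-to-oxygen silyl shift that an ortho-silyl phenol with a neighbouring triflate can undergo.

Step 3
Reactants: 6 3-(allyloxy)-2-(trimethylsilyl)phenyl trifluoromethanesulfonate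
Product: 7 4-allyl-3-hydroxy-2-(trimethylsilyl)phenyl trifluoromethanesulfonate
Conditions: 1,2-dichlorobenzene, 180 °C, sealed tube
Reagents that add atoms: none
Why: Aromatic Claisen rearrangement ([3,3] shift, then tautomerization) should deliver the allyl group to C4, the only hydrogen-bearing ortho carbon of the ether, because the other ortho position is blocked by the silyl group.

Step 4
Reactants: 7 4-allyl-3-hydroxy-2-(trimethylsilyl)phenyl trifluoromethanesulfonate
Product: 8 4-allyl-3-[(tert-butoxycarbonyl)oxy]-2-(trimethylsilyl)phenyl trifluoromethanesulfonate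
Conditions: Boc2O, DMAP (cat.), CH2Cl2, 0 °C to rt
Reagents that add atoms: di-tert-butyl dicarbonate, CC(C)(C)OC(=O)OC(=O)OC(C)(C)C
Why: DMAP-catalysed acylation of the phenol gives the aryl tert-butyl carbonate, chosen because it is hindered enough to resist attack by the phenoxide and fluoride used in step 6.

Step 5
Reactants: 9 2-hydroxy-3-methoxy-5-methylbenzaldehyde
Product: 10 2-(1,3-dioxolan-2-yl)-6-methoxy-4-methylphenol
Conditions: HOCH2CH2OH, p-TsOH·H2O (cat.), toluene, reflux, Dean–Stark trap
Reagents that add atoms: ethylene glycol, OCCO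
Why: Acid-catalysed acetalization with azeotropic removal of water masks the aldehyde, which would otherwise trap the aryl anion of step 6 intramolecularly as a xanthenol.

Step 6
Reactants: 8 4-allyl-3-[(tert-butoxycarbonyl)oxy]-2-(trimethylsilyl)phenyl trifluoromethanesulfonate; 10 2-(1,3-dioxolan-2-yl)-6-methoxy-4-methylphenol
Product: 15 tert-butyl 3-allyl-6-[2-(1,3-dioxolan-2-yl)-6-methoxy-4-methylphenoxy]-2-hydroxybenzoate, via potassium phenoxide 11 (not isolated), via aryne 12 (not isolated), via aryl anion 13 (not isolated), via rearranged potassium phenoxide 14 (not isolated)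
Conditions: 10, KH, THF, 0 °C; then 8, KF, 18-crown-6, THF, 0 °C to rt; aq NH4Cl
Reagents that add atoms: none
Why: Proposed new method: fluoride attack at silicon of 8 and loss of triflate should give aryne 12 (triple bond between C1 and C6 of ring A, carbonate oxygen on C2); the inductively withdrawing oxygen at C2 distorts the triple bond and stabilizes negative charge at C1, so phenoxide 11 is expected to add at C6, as oxygen nucleophiles do with 3-alkoxyarynes. The resulting aryl anion 13 sits ortho to the carbonate and should attack its carbonyl in an anionic ortho-Fries (1,3 O-to-C) shift through a four-membered transition state, expelling the ring A phenoxide as the best leaving group, so that the ether oxygen at C6 and the ester carbon at C1 are installed in one operation. The closest known reaction types are the O-arylation of phenols with ortho-silylaryl triflates, the anionic Fries rearrangement of ortho-metalated aryl carbamates and tert-butyl carbonates, and addition/thia-Fries cascades of 3-sulfonyloxyarynes; their combination on a carbonate-bearing aryne has not been shown. No ring is closed and no stereocentre is formed. Three selectivities are needed: the regiochemistry of addition (secured by the C2 oxygen), loss of triflate from the first carbanion ahead of its own attack on the Boc group (secured by the far better leaving-group ability of triflate), and Fries shift ahead of protonation of 13 (secured by complete deprotonation of 10 with KH and by THF in place of acetonitrile).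

Step 7
Reactants: 15 tert-butyl 3-allyl-6-[2-(1,3-dioxolan-2-yl)-6-methoxy-4-methylphenoxy]-2-hydroxybenzoate
Product: 16 3-allyl-6-(2-formyl-6-hydroxy-4-methylphenoxy)-2-hydroxybenzoic acid
Conditions: BBr3 (excess), CH2Cl2, −78 to 0 °C; then H2O
Reagents that add atoms: water, O
Why: Lewis-acid ether cleavage with BBr3 should remove the aryl methyl ether, the tert-butyl ester and the dioxolane in one operation; an allyl group ortho to a phenol is known to survive these conditions whereas a prenyl group would not, which is why the side chain is still allyl at this stage.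

Step 8
Reactants: 16 3-allyl-6-(2-formyl-6-hydroxy-4-methylphenoxy)-2-hydroxybenzoic acid
Product: 17 6-(2-formyl-6-hydroxy-4-methylphenoxy)-2-hydroxy-3-(3-methylbut-2-en-1-yl)benzoic acid
Conditions: 2-methyl-2-butene (excess), second-generation Grubbs catalyst (H2IMes)(PCy3)Cl2Ru=CHPh (cat.), CH2Cl2, 40 °C
Reagents that add atoms: 2-methylbut-2-ene, CC=C(C)C
Why: Olefin cross-metathesis of the terminal allyl group with excess 2-methyl-2-butene should convert it into the prenyl group, a transformation that tolerates free phenols, carboxylic acids and aldehydes.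

Step 9
Reactants: 17 6-(2-formyl-6-hydroxy-4-methylphenoxy)-2-hydroxy-3-(3-methylbut-2-en-1-yl)benzoic acid
Product: 18 2-hydroxy-6-[2-hydroxy-6-(hydroxymethyl)-4-methylphenoxy]-3-(3-methylbut-2-en-1-yl)benzoic acid (target)
Conditions: NaBH4, MeOH/THF, 0 °C; then 1 M HCl to pH 3, 0 °C
Reagents that add atoms: none
Why: Chemoselective hydride reduction of the aryl aldehyde with NaBH4 should give the benzylic alcohol, the carboxylate and the trisubstituted alkene being inert.

**Compound list**
1 | 2-bromobenzene-1,3-diol | Oc1cccc(O)c1Br | starting material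
2 | 2-bromo-1,3-bis(trimethylsilyloxy)benzene | C[Si](C)(C)Oc1cccc(O[Si](C)(C)C)c1Br | intermediate
3 | lithium 2-(trimethylsilyl)-3-(trimethylsilyloxy)phenoxide | [Li+].[O-]c1cccc(O[Si](C)(C)C)c1[Si](C)(C)C | intermediate
4 | 2-(trimethylsilyl)-3-(trimethylsilyloxy)phenyl trifluoromethanesulfonate | C[Si](C)(C)Oc1cccc(OS(=O)(=O)C(F)(F)F)c1[Si](C)(C)C | intermediate
5 | 3-hydroxy-2-(trimethylsilyl)phenyl trifluoromethanesulfonate | C[Si](C)(C)c1c(O)cccc1OS(=O)(=O)C(F)(F)F | intermediate
6 | 3-(allyloxy)-2-(trimethylsilyl)phenyl trifluoromethanesulfonate | C=CCOc1cccc(OS(=O)(=O)C(F)(F)F)c1[Si](C)(C)C | intermediate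
7 | 4-allyl-3-hydroxy-2-(trimethylsilyl)phenyl trifluoromethanesulfonate | C=CCc1ccc(OS(=O)(=O)C(F)(F)F)c([Si](C)(C)C)c1O | intermediate
8 | 4-allyl-3-[(tert-butoxycarbonyl)oxy]-2-(trimethylsilyl)phenyl trifluoromethanesulfonate | C=CCc1ccc(OS(=O)(=O)C(F)(F)F)c([Si](C)(C)C)c1OC(=O)OC(C)(C)C | intermediate
9 | 2-hydroxy-3-methoxy-5-methylbenzaldehyde | COc1cc(C)cc(C=O)c1O | starting material
10 | 2-(1,3-dioxolan-2-yl)-6-methoxy-4-methylphenol | COc1cc(C)cc(C2OCCO2)c1O | intermediate
11 | potassium 2-(1,3-dioxolan-2-yl)-6-methoxy-4-methylphenoxide | [K+].[O-]c1c(OC)cc(C)cc1C1OCCO1 | intermediate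
12 | 6-allyl-2,3-didehydrophenyl tert-butyl carbonate (aryne) | C=CCC1=C(OC(=O)OC(C)(C)C)C#CC=C1 | intermediate
13 | potassium 3-allyl-2-[(tert-butoxycarbonyl)oxy]-6-[2-(1,3-dioxolan-2-yl)-6-methoxy-4-methylphenoxy]phenide | [K+].C=CCc1ccc(Oc2c(OC)cc(C)cc2C2OCCO2)[c-]c1OC(=O)OC(C)(C)C | intermediate
14 | potassium 6-allyl-2-(tert-butoxycarbonyl)-3-[2-(1,3-dioxolan-2-yl)-6-methoxy-4-methylphenoxy]phenoxide | [K+].C=CCc1ccc(Oc2c(OC)cc(C)cc2C2OCCO2)c(C(=O)OC(C)(C)C)c1[O-] | intermediate
15 | tert-butyl 3-allyl-6-[2-(1,3-dioxolan-2-yl)-6-methoxy-4-methylphenoxy]-2-hydroxybenzoate | C=CCc1ccc(Oc2c(OC)cc(C)cc2C2OCCO2)c(C(=O)OC(C)(C)C)c1O | intermediate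
16 | 3-allyl-6-(2-formyl-6-hydroxy-4-methylphenoxy)-2-hydroxybenzoic acid | C=CCc1ccc(Oc2c(O)cc(C)cc2C=O)c(C(=O)O)c1O | intermediate
17 | 6-(2-formyl-6-hydroxy-4-methylphenoxy)-2-hydroxy-3-(3-methylbut-2-en-1-yl)benzoic acid | CC(C)=CCc1ccc(Oc2c(O)cc(C)cc2C=O)c(C(=O)O)c1O | intermediate
18 | 2-hydroxy-6-[2-hydroxy-6-(hydroxymethyl)-4-methylphenoxy]-3-(3-methylbut-2-en-1-yl)benzoic acid | CC(C)=CCc1ccc(Oc2c(O)cc(C)cc2CO)c(C(=O)O)c1O | target

**Step count**
Total: 9 steps. Longest linear sequence: 8 steps (steps 1–4 and 6–9); step 5 is the one-step branch to ring B.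

**Steps most likely to fail, with fallbacks**

1. Step 6 (key step, proposed new method). Possible failures are attack of the first carbanion on the carbonate before triflate is lost, transfer of the Boc group from 8 to the phenoxide nucleophile, and protonation of the aryl anion before the Fries shift. The fallback uses known chemistry and forms the ether bond and the carboxyl carbon in separate operations. It sets out from 7: MOMCl and i-Pr2NEt in CH2Cl2 would give 4-allyl-3-(methoxymethoxy)-2-(trimethylsilyl)phenyl trifluoromethanesulfonate F1. Aryne generation from F1 with CsF in MeCN at rt in the presence of the free phenol 10 would give, by the established O-arylation of phenols with 3-alkoxyarynes and protonation of the aryl anion, 2-{2-[4-allyl-3-(methoxymethoxy)phenoxy]-3-methoxy-5-methylphenyl}-1,3-dioxolane F2. Directed ortho-lithiation between the two oxygen substituents of ring A (n-BuLi, THF, −78 to −20 °C) and quench with CO2 would give 3-allyl-6-[2-(1,3-dioxolan-2-yl)-6-methoxy-4-methylphenoxy]-2-(methoxymethoxy)benzoic acid F3. BBr3 under the conditions of step 7 would then cleave the MOM ether together with the methyl ether and the acetal, and the route is rejoined at 16.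

2. Step 3. The allyl group may migrate to the silyl-bearing ortho carbon with loss of silicon, or the product phenol may undergo thermal carbon-to-oxygen silyl migration and release an aryne prematurely. The fallback introduces the allyl group after ring A has been assembled and sets out from 5. Boc2O and DMAP would give 3-[(tert-butoxycarbonyl)oxy]-2-(trimethylsilyl)phenyl trifluoromethanesulfonate F4. The cascade of step 6 with phenoxide 11 would give tert-butyl 2-[2-(1,3-dioxolan-2-yl)-6-methoxy-4-methylphenoxy]-6-hydroxybenzoate F5. Allyl bromide and K2CO3 in DMF would give tert-butyl 2-(allyloxy)-6-[2-(1,3-dioxolan-2-yl)-6-methoxy-4-methylphenoxy]benzoate F6. Aromatic Claisen rearrangement of F6 (1,2-dichlorobenzene, 180 °C) would place the allyl group on the only free ortho carbon of the salicylate, and the route is rejoined at 15; partial thermal loss of the tert-butyl group would be harmless, since step 7 removes it anyway.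

3. Step 7. Possible failures are hydrobromination of the allyl group or its cyclization onto the neighbouring phenol, tert-butylation of the electron-rich rings, and decarboxylation of the 2,6-dioxygenated benzoic acid. The fallback moves the ether cleavage to the stage of the simple aldehyde and uses only acid-labile groups afterwards; it sets out from 9. BBr3 in CH2Cl2 would give 2,3-dihydroxy-5-methylbenzaldehyde F7. Alkylation of the dianion at the more nucleophilic 3-oxygen (NaH, 2 equiv, DMSO; MOMCl, 1 equiv) would give 2-hydroxy-3-(methoxymethoxy)-5-methylbenzaldehyde F8. Mild acetalization (ethylene glycol, HC(OEt)3, PPTS) would give 2-(1,3-dioxolan-2-yl)-6-(methoxymethoxy)-4-methylphenol F9. The cascade of step 6 with 8 would give tert-butyl 3-allyl-6-[2-(1,3-dioxolan-2-yl)-6-(methoxymethoxy)-4-methylphenoxy]-2-hydroxybenzoate F10. TFA in CH2Cl2/H2O (0 °C to rt), to which the allyl group is inert, would remove the tert-butyl ester, the MOM ether and the dioxolane, and the route is rejoined at 16.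

**Further compounds**
F1 | step 6 | 4-allyl-3-(methoxymethoxy)-2-(trimethylsilyl)phenyl trifluoromethanesulfonate | C=CCc1ccc(OS(=O)(=O)C(F)(F)F)c([Si](C)(C)C)c1OCOC
F2 | step 6 | 2-{2-[4-allyl-3-(methoxymethoxy)phenoxy]-3-methoxy-5-methylphenyl}-1,3-dioxolane | C=CCc1ccc(Oc2c(OC)cc(C)cc2C2OCCO2)cc1OCOC
F3 | step 6 | 3-allyl-6-[2-(1,3-dioxolan-2-yl)-6-methoxy-4-methylphenoxy]-2-(methoxymethoxy)benzoic acid | C=CCc1ccc(Oc2c(OC)cc(C)cc2C2OCCO2)c(C(=O)O)c1OCOC
F4 | step 3 | 3-[(tert-butoxycarbonyl)oxy]-2-(trimethylsilyl)phenyl trifluoromethanesulfonate | CC(C)(C)OC(=O)Oc1cccc(OS(=O)(=O)C(F)(F)F)c1[Si](C)(C)C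
F5 | step 3 | tert-butyl 2-[2-(1,3-dioxolan-2-yl)-6-methoxy-4-methylphenoxy]-6-hydroxybenzoate | COc1cc(C)cc(C2OCCO2)c1Oc1cccc(O)c1C(=O)OC(C)(C)C
F6 | step 3 | tert-butyl 2-(allyloxy)-6-[2-(1,3-dioxolan-2-yl)-6-methoxy-4-methylphenoxy]benzoate | C=CCOc1cccc(Oc2c(OC)cc(C)cc2C2OCCO2)c1C(=O)OC(C)(C)C
F7 | step 7 | 2,3-dihydroxy-5-methylbenzaldehyde | Cc1cc(O)c(O)c(C=O)c1
F8 | step 7 | 2-hydroxy-3-(methoxymethoxy)-5-methylbenzaldehyde | COCOc1cc(C)cc(C=O)c1O
F9 | step 7 | 2-(1,3-dioxolan-2-yl)-6-(methoxymethoxy)-4-methylphenol | COCOc1cc(C)cc(C2OCCO2)c1O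
F10 | step 7 | tert-butyl 3-allyl-6-[2-(1,3-dioxolan-2-yl)-6-(methoxymethoxy)-4-methylphenoxy]-2-hydroxybenzoate | C=CCc1ccc(Oc2c(OCOC)cc(C)cc2C2OCCO2)c(C(=O)OC(C)(C)C)c1O
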